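The route rests on cutting the (E)-tetradecylidene tail on ring carbon C3 of the 5-methylene-oxolan-2-one between its third and fourth carbons (C1' = exocyclic alkene carbon). This C3'–C4' bond is a CH2–CH2 link whose nearer carbon is only homoallylic to the C3=C1' double bond and which is insulated from every functional group. A mixed Kolbe electrolysis forms it last: the complete, unprotected dimeric ester carrying an (E)-3-carboxypropylidene stub is co-electrolysed with excess lauric acid, and the primary homoallylic and undecyl radicals combine to give the target directly. Both halves arise from skipped diynols by syn- or trans-hydrostannation and Pd methoxycarbonylation.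

Key step: step 14

Assumption: (S,S)-ProPhenol/Me2Zn is assumed to deliver the alkynylzinc to the Si face of ynal 2; if the sense proves opposite, (R,R)-ProPhenol is used in steps 1 and 6 and nothing else changes.
Remark: along each branch the R/S descriptor of the carbinol carbon switches only because CIP priorities change (Sn, Si-alkynyl, C=O); the centre is never inverted.

Step 1
Reactants: 1 tert-butyl pent-4-ynoate; 2 3-(triisopropylsilyl)prop-2-ynal
Product: 3 tert-butyl (6S)-6-hydroxy-8-(triisopropylsilyl)octa-4,7-diynoate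
Conditions: Me2Zn, (S,S)-ProPhenol (20 mol%), Ph3PO (40 mol%), toluene, 4 °C; dil. HCl quench
Reagents that add atoms: none
Why: Zn–ProPhenol asymmetric alkynylation of an aldehyde: the alkynylzinc formed from 1 and Me2Zn (the tert-butyl ester is inert to it) is delivered in the chiral dinuclear zinc pocket to the Si face of ynal 2, which sets the carbinol centre as 6S, while the TIPS group shields the ynal β-carbon from conjugate addition.

Step 2
Reactants: 3 tert-butyl (6S)-6-hydroxy-8-(triisopropylsilyl)octa-4,7-diynoate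
Product: 4 tert-butyl (4E,6R)-6-hydroxy-5-(tributylstannyl)-8-(triisopropylsilyl)oct-4-en-7-ynoate
Conditions: Bu3SnH, PdCl2(PPh3)2 (cat.), THF, 0 °C to rt
Reagents that add atoms: tributyltin hydride, CCCC[SnH](CCCC)CCCC
Why: Pd(0)-catalysed hydrostannation is a syn addition in which, for propargylic alcohols, hydride goes to the distal and tin to the carbinol-bearing alkyne carbon, and the TIPS-capped alkyne is too hindered to react, so H and Sn end up cis and the ester chain trans to tin (4E), the geometry the lactone half needs.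

Step 3
Reactants: 4 tert-butyl (4E,6R)-6-hydroxy-5-(tributylstannyl)-8-(triisopropylsilyl)oct-4-en-7-ynoate
Product: 5 6-tert-butyl 1-methyl (2E)-2-[(1S)-1-hydroxy-3-(triisopropylsilyl)prop-2-yn-1-yl]hex-2-enedioate
Conditions: CO (1 atm), Pd(OAc)2 (cat.), Ph3As (cat.), 1,4-benzoquinone, TFA (cat.), MeOH, rt
Reagents that add atoms: carbon monoxide, [C-]#[O+]; methanol, CO
Why: Pd(II)-catalysed oxidative methoxycarbonylation of an alkenylstannane (Sn-to-Pd transmetalation, CO insertion, methanolysis, benzoquinone reoxidation) replaces tin by CO2Me with retention of the alkene geometry and tolerates the free allylic alcohol.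

Step 4
Reactants: 5 6-tert-butyl 1-methyl (2E)-2-[(1S)-1-hydroxy-3-(triisopropylsilyl)prop-2-yn-1-yl]hex-2-enedioate
Product: 7 (2E)-6-tert-butoxy-2-[(1R)-1-hydroxyprop-2-yn-1-yl]-6-oxohex-2-enoic acid, via desilylated diester 6 (not isolated)
Conditions: TBAF, THF, 0 °C; then LiOH, THF/MeOH/H2O, rt; dil. HCl to pH 3
Reagents that add atoms: lithium hydroxide, [Li+].[OH-]
Why: Fluoride cleaves the alkynyl C–Si bond and lithium hydroxide then saponifies the methyl ester, the tert-butyl ester being sterically inert to hydroxide; no stereo-element is touched.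

Step 5
Reactants: 7 (2E)-6-tert-butoxy-2-[(1R)-1-hydroxyprop-2-yn-1-yl]-6-oxohex-2-enoic acid
Product: 8 tert-butyl (4E)-4-[(4S)-4-hydroxy-5-methylidene-2-oxooxolan-3-ylidene]butanoate
Conditions: AgNO3 (10 mol%), acetone, rt, dark
Reagents that add atoms: none
Why: Ag(I)-catalysed cycloisomerisation of a pent-4-ynoic acid: the carboxylate adds 5-exo-dig to the silver-activated terminal alkyne and protodemetalation gives the γ-methylene (enol) lactone under neutral conditions that leave the free alcohol, the E alkene and the stereocentre untouched.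

Step 6
Reactants: 9 pentadec-1-yne; 2 3-(triisopropylsilyl)prop-2-ynal
Product: 10 (3S)-1-(triisopropylsilyl)octadeca-1,4-diyn-3-ol
Conditions: Me2Zn, (S,S)-ProPhenol (20 mol%), Ph3PO (40 mol%), toluene, 4 °C; dil. HCl quench
Reagents that add atoms: none
Why: The same Zn–ProPhenol asymmetric alkynylation as in step 1, the alkynylzinc from 9 adding to the Si face of 2 to set the carbinol centre as 3S.

Step 7
Reactants: 10 (3S)-1-(triisopropylsilyl)octadeca-1,4-diyn-3-ol
Product: 11 (3R,4Z)-4-(tributylstannyl)-1-(triisopropylsilyl)octadec-4-en-1-yn-3-ol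
Conditions: Bu3SnH, [Cp*RuCl]4 (cat.), CH2Cl2, rt
Reagents that add atoms: tributyltin hydride, CCCC[SnH](CCCC)CCCC
Why: Ru-catalysed trans-hydrostannation: the propargylic OH hydrogen-bonds to the chloride of the Cp*RuCl catalyst and steers tin to the adjacent alkyne carbon with anti delivery of H and Sn, while the TIPS-capped alkyne is too hindered to bind the Cp*Ru fragment, so the alkyl chain ends up cis to tin (4Z).

Step 8
Reactants: 11 (3R,4Z)-4-(tributylstannyl)-1-(triisopropylsilyl)octadec-4-en-1-yn-3-ol
Product: 12 methyl (2Z)-2-[(1S)-1-hydroxy-3-(triisopropylsilyl)prop-2-yn-1-yl]hexadec-2-enoate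
Conditions: CO (1 atm), Pd(OAc)2 (cat.), Ph3As (cat.), 1,4-benzoquinone, TFA (cat.), MeOH, rt
Reagents that add atoms: carbon monoxide, [C-]#[O+]; methanol, CO
Why: The same stereoretentive Pd(II)-catalysed oxidative methoxycarbonylation of an alkenylstannane as in step 3 places the ester cis to the alkyl chain (2Z).

Step 9
Reactants: 12 methyl (2Z)-2-[(1S)-1-hydroxy-3-(triisopropylsilyl)prop-2-yn-1-yl]hexadec-2-enoate
Product: 14 (2Z)-2-[(1R)-1-hydroxyprop-2-yn-1-yl]hexadec-2-enoic acid, via desilylated methyl ester 13 (not isolated)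
Conditions: TBAF, THF, 0 °C; then LiOH, THF/MeOH/H2O, rt; dil. HCl to pH 3
Reagents that add atoms: lithium hydroxide, [Li+].[OH-]
Why: Fluoride-mediated protodesilylation of the alkynylsilane followed by saponification of the methyl ester, neither of which touches the Z alkene or the carbinol centre.

Step 10
Reactants: 14 (2Z)-2-[(1R)-1-hydroxyprop-2-yn-1-yl]hexadec-2-enoic acid
Product: 16 (2Z)-2-[(1S)-1-hydroxy-2-oxopropyl]hexadec-2-enoic acid, via Z-enol lactone 15 (not isolated)
Conditions: AgNO3 (10 mol%), acetone, rt; then 1 M HCl, THF, rt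
Reagents that add atoms: water, O
Why: Ag(I)-catalysed 5-exo-dig cycloisomerisation gives enol lactone 15, and its acid-catalysed hydrolysis (C-protonation of the enol ester, addition of water, collapse of the lactol) unveils the methyl ketone, a carboxyl-directed Markovnikov hydration that avoids base and so should not epimerise the new α-ketol centre.

Step 11
Reactants: 16 (2Z)-2-[(1S)-1-hydroxy-2-oxopropyl]hexadec-2-enoic acid
Product: 18 (2Z)-2-[(1S)-2-oxo-1-(triethylsilyloxy)propyl]hexadec-2-enoic acid, via bis-TES derivative 17 (not isolated)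
Conditions: TESCl, imidazole, DMF, 0 °C; then THF/H2O, AcOH (cat.)
Reagents that add atoms: chlorotriethylsilane, CC[Si](Cl)(CC)CC
Why: Silylation with TESCl/imidazole caps the secondary α-ketol hydroxyl (and transiently the acid) without enolising the ketone, and the labile silyl ester is hydrolysed selectively on mild aqueous work-up.

Step 12
Reactants: 18 (2Z)-2-[(1S)-2-oxo-1-(triethylsilyloxy)propyl]hexadec-2-enoic acid; 8 tert-butyl (4E)-4-[(4S)-4-hydroxy-5-methylidene-2-oxooxolan-3-ylidene]butanoate
Product: 20 (3S,4E)-4-(4-tert-butoxy-4-oxobutylidene)-2-methylidene-5-oxooxolan-3-yl (2Z)-2-[(1S)-2-oxo-1-(triethylsilyloxy)propyl]hexadec-2-enoate, via mixed anhydride 19 (not isolated)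
Conditions: 2,4,6-Cl3C6H2COCl, Et3N, toluene, 0 °C; then 8, DMAP (0.3 equiv), 0 °C to rt
Reagents that add atoms: none
Why: Yamaguchi esterification: the mixed anhydride 19 acylates the hindered secondary allylic alcohol of 8 at oxygen, so both stereocentres are retained, and the low temperature with substoichiometric DMAP is chosen to limit Z-to-E isomerisation of the acyl donor and acyl transfer from the enol lactone.

Step 13
Reactants: 20 (3S,4E)-4-(4-tert-butoxy-4-oxobutylidene)-2-methylidene-5-oxooxolan-3-yl (2Z)-2-[(1S)-2-oxo-1-(triethylsilyloxy)propyl]hexadec-2-enoate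
Product: 21 (4E)-4-[(4S)-4-{[(2Z)-2-[(1S)-1-hydroxy-2-oxopropyl]hexadec-2-enoyl]oxy}-5-methylidene-2-oxooxolan-3-ylidene]butanoic acid
Conditions: TFA/CH2Cl2 (1:4), 0 °C to rt; aqueous work-up
Reagents that add atoms: none
Why: Acidolysis: TFA cleaves the tert-butyl ester by an E1 path (isobutene) and the TES ether in the same operation, while the enol ester, far less basic than an enol ether, and the allylic ester should survive short exposure to anhydrous acid.

Step 14
Reactants: 21 (4E)-4-[(4S)-4-{[(2Z)-2-[(1S)-1-hydroxy-2-oxopropyl]hexadec-2-enoyl]oxy}-5-methylidene-2-oxooxolan-3-ylidene]butanoic acid; 22 dodecanoic acid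
Product: 23 (3S,4E)-2-methylidene-5-oxo-4-tetradecylideneoxolan-3-yl (2Z)-2-[(1S)-1-hydroxy-2-oxopropyl]hexadec-2-enoate (CNP0377581.1)
Conditions: 22 (10 equiv), KOH (10 mol% of total acid), acetone, RVC anode/RVC cathode, undivided cell, rapid alternating polarity (50 ms), constant current, rt
Reagents that add atoms: none
Why: Anodic one-electron oxidation of the two carboxylates and loss of CO2 give the primary homoallylic radical of 21 and the undecyl radical, which recombine in the radical-rich layer at the anode to form the C3'–C4' bond (mixed Kolbe electrolysis). The closest known reaction is the classical hetero-Kolbe coupling of two unbranched aliphatic acids with the cheap partner in excess, here in its alternating-polarity acetone variant. No ring is closed and no stereocentre is formed; both existing centres lie far from the radical site and are not touched. The step needs cross- over homo-coupling, secured by the tenfold excess of 22 (docosane is removed by chromatography), and radical rather than carbocation chemistry, secured by the unbranched α-CH2 acid, which disfavours Hofer–Moest oxidation. It also needs the E alkene and the Michael acceptors to survive: the radical is homoallylic, not allylic, so it cannot transpose, its 3-exo closure should be slow and reversible against radical–radical coupling, and the β-alkylated enoates are poor acceptors for alkyl radicals. The non-nucleophilic solvent and the catalytic amount of base keep the enol lactone, the allylic ester and the α-ketol away from alkoxide.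

Compound list
1 | tert-butyl pent-4-ynoate | C#CCCC(=O)OC(C)(C)C | starting material
2 | 3-(triisopropylsilyl)prop-2-ynal | O=CC#C[Si](C(C)C)(C(C)C)C(C)C | starting material
3 | tert-butyl (6S)-6-hydroxy-8-(triisopropylsilyl)octa-4,7-diynoate | CC(C)(C)OC(=O)CCC#C[C@H](O)C#C[Si](C(C)C)(C(C)C)C(C)C | intermediate
4 | tert-butyl (4E,6R)-6-hydroxy-5-(tributylstannyl)-8-(triisopropylsilyl)oct-4-en-7-ynoate | CC(C)(C)OC(=O)CC/C=C(/[Sn](CCCC)(CCCC)CCCC)[C@H](O)C#C[Si](C(C)C)(C(C)C)C(C)C | intermediate
5 | 6-tert-butyl 1-methyl (2E)-2-[(1S)-1-hydroxy-3-(triisopropylsilyl)prop-2-yn-1-yl]hex-2-enedioate | COC(=O)/C(=C/CCC(=O)OC(C)(C)C)[C@H](O)C#C[Si](C(C)C)(C(C)C)C(C)C | intermediate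
6 | 6-tert-butyl 1-methyl (2E)-2-[(1R)-1-hydroxyprop-2-yn-1-yl]hex-2-enedioate | COC(=O)/C(=C/CCC(=O)OC(C)(C)C)[C@H](O)C#C | intermediate (not isolated)
7 | (2E)-6-tert-butoxy-2-[(1R)-1-hydroxyprop-2-yn-1-yl]-6-oxohex-2-enoic acid | OC(=O)/C(=C/CCC(=O)OC(C)(C)C)[C@H](O)C#C | intermediate
8 | tert-butyl (4E)-4-[(4S)-4-hydroxy-5-methylidene-2-oxooxolan-3-ylidene]butanoate | C=C1OC(=O)/C(=C/CCC(=O)OC(C)(C)C)[C@@H]1O | intermediate
9 | pentadec-1-yne | C#CCCCCCCCCCCCCC | starting material
10 | (3S)-1-(triisopropylsilyl)octadeca-1,4-diyn-3-ol | CCCCCCCCCCCCCC#C[C@H](O)C#C[Si](C(C)C)(C(C)C)C(C)C | intermediate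
11 | (3R,4Z)-4-(tributylstannyl)-1-(triisopropylsilyl)octadec-4-en-1-yn-3-ol | CCCCCCCCCCCCC/C=C(\[Sn](CCCC)(CCCC)CCCC)[C@H](O)C#C[Si](C(C)C)(C(C)C)C(C)C | intermediate
12 | methyl (2Z)-2-[(1S)-1-hydroxy-3-(triisopropylsilyl)prop-2-yn-1-yl]hexadec-2-enoate | COC(=O)/C(=C\CCCCCCCCCCCCC)[C@H](O)C#C[Si](C(C)C)(C(C)C)C(C)C | intermediate
13 | methyl (2Z)-2-[(1R)-1-hydroxyprop-2-yn-1-yl]hexadec-2-enoate | COC(=O)/C(=C\CCCCCCCCCCCCC)[C@H](O)C#C | intermediate (not isolated)
14 | (2Z)-2-[(1R)-1-hydroxyprop-2-yn-1-yl]hexadec-2-enoic acid | OC(=O)/C(=C\CCCCCCCCCCCCC)[C@H](O)C#C | intermediate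
15 | (3Z,4S)-4-hydroxy-5-methylidene-3-tetradecylideneoxolan-2-one | C=C1OC(=O)/C(=C\CCCCCCCCCCCCC)[C@@H]1O | intermediate (not isolated)
16 | (2Z)-2-[(1S)-1-hydroxy-2-oxopropyl]hexadec-2-enoic acid | OC(=O)/C(=C\CCCCCCCCCCCCC)[C@H](O)C(C)=O | intermediate
17 | triethylsilyl (2Z)-2-[(1S)-2-oxo-1-(triethylsilyloxy)propyl]hexadec-2-enoate | CC[Si](CC)(CC)OC(=O)/C(=C\CCCCCCCCCCCCC)[C@H](O[Si](CC)(CC)CC)C(C)=O | intermediate (not isolated)
18 | (2Z)-2-[(1S)-2-oxo-1-(triethylsilyloxy)propyl]hexadec-2-enoic acid | OC(=O)/C(=C\CCCCCCCCCCCCC)[C@H](O[Si](CC)(CC)CC)C(C)=O | intermediate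
19 | (2Z)-2-[(1S)-2-oxo-1-(triethylsilyloxy)propyl]hexadec-2-enoic 2,4,6-trichlorobenzoic anhydride | O=C(OC(=O)/C(=C\CCCCCCCCCCCCC)[C@H](O[Si](CC)(CC)CC)C(C)=O)c1c(Cl)cc(Cl)cc1Cl | intermediate (not isolated)
20 | (3S,4E)-4-(4-tert-butoxy-4-oxobutylidene)-2-methylidene-5-oxooxolan-3-yl (2Z)-2-[(1S)-2-oxo-1-(triethylsilyloxy)propyl]hexadec-2-enoate | C=C1OC(=O)/C(=C/CCC(=O)OC(C)(C)C)[C@@H]1OC(=O)/C(=C\CCCCCCCCCCCCC)[C@H](O[Si](CC)(CC)CC)C(C)=O | intermediate
21 | (4E)-4-[(4S)-4-{[(2Z)-2-[(1S)-1-hydroxy-2-oxopropyl]hexadec-2-enoyl]oxy}-5-methylidene-2-oxooxolan-3-ylidene]butanoic acid | C=C1OC(=O)/C(=C/CCC(=O)O)[C@@H]1OC(=O)/C(=C\CCCCCCCCCCCCC)[C@H](O)C(C)=O | intermediate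
22 | dodecanoic acid (lauric acid) | CCCCCCCCCCCC(=O)O | starting material
23 | (3S,4E)-2-methylidene-5-oxo-4-tetradecylideneoxolan-3-yl (2Z)-2-[(1S)-1-hydroxy-2-oxopropyl]hexadec-2-enoate | C=C1OC(=O)/C(=C/CCCCCCCCCCCCC)[C@@H]1OC(=O)/C(=C\CCCCCCCCCCCCC)[C@H](O)C(C)=O | target

Total step count: 14. Longest linear sequence: 9 steps (steps 6–14, from 9 and 2).

Steps most likely to fail

Step 14. The E geometry could be lost through reversible 3-exo closure of the homoallylic radical onto the alkylidene lactone, the radical could be over-oxidised to a cation, or the enol lactone and allylic ester could degrade at the electrodes before coupling. The fallback sets out from 21 and returns at 23. Acid 21 would be condensed with N-hydroxyphthalimide and diisopropylcarbodiimide in CH2Cl2 to the redox-active N-(acyloxy)phthalimide ester of 21 F1. F1 would then be coupled with excess undecylzinc bromide (from 1-bromoundecane and zinc) under NiCl2·glyme and 4,4'-di-tert-butyl-2,2'-bipyridine in THF/DMF at room temperature. This nickel-catalysed decarboxylative alkyl–alkyl coupling forms the same C3'–C4' bond under mildly reducing, non-electrolytic conditions, the alkyl radical being captured by nickel instead of by a second free radical.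

Step 12. DMAP may isomerise the Z acyl donor to E by conjugate addition–elimination, the activated γ-keto acid may cyclise to its own enol lactone, and the enol lactone of 8 may itself transfer its acyl group. The fallback sets out from 18 and 8 and returns at 20. Acid 18 would be converted with 2,2'-dipyridyl disulfide and PPh3 in CH2Cl2 into the S-pyridin-2-yl thioester of 18 F2. F2 would then be activated towards alcohol 8 with AgOTf in toluene at room temperature. This thiophilic, amine-free activation avoids both the nucleophilic catalyst and the base.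

Step 2. Tin may be delivered in part to the distal alkyne carbon, giving poor regiocontrol. The fallback sets out from 3 and returns at 4. Diynol 3 would be oxidised with MnO2 in CH2Cl2 to the diynone tert-butyl 6-oxo-8-(triisopropylsilyl)octa-4,7-diynoate F3. Pd(PPh3)4/Bu3SnH in THF at 0 °C should then place tin α to the carbonyl by syn addition under electronic control, giving tert-butyl (4E)-6-oxo-5-(tributylstannyl)-8-(triisopropylsilyl)oct-4-en-7-ynoate F4. Reduction of F4 with (S)-Me-CBS/catecholborane in toluene at −78 °C, the stannylvinyl group acting as the large and the alkynyl as the small substituent, should return (6R)-4. The same reduction would also repair insufficient enantiopurity from step 1.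

Further compounds
F1 | step 14 | 1,3-dioxoisoindolin-2-yl (4E)-4-[(4S)-4-{[(2Z)-2-[(1S)-1-hydroxy-2-oxopropyl]hexadec-2-enoyl]oxy}-5-methylidene-2-oxooxolan-3-ylidene]butanoate | C=C1OC(=O)/C(=C/CCC(=O)ON2C(=O)c3ccccc3C2=O)[C@@H]1OC(=O)/C(=C\CCCCCCCCCCCCC)[C@H](O)C(C)=O
F2 | step 12 | S-pyridin-2-yl (2Z)-2-[(1S)-2-oxo-1-(triethylsilyloxy)propyl]hexadec-2-enethioate | O=C(Sc1ccccn1)/C(=C\CCCCCCCCCCCCC)[C@H](O[Si](CC)(CC)CC)C(C)=O
F3 | step 2 | tert-butyl 6-oxo-8-(triisopropylsilyl)octa-4,7-diynoate | CC(C)(C)OC(=O)CCC#CC(=O)C#C[Si](C(C)C)(C(C)C)C(C)C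
F4 | step 2 | tert-butyl (4E)-6-oxo-5-(tributylstannyl)-8-(triisopropylsilyl)oct-4-en-7-ynoate | CC(C)(C)OC(=O)CC/C=C(/[Sn](CCCC)(CCCC)CCCC)C(=O)C#C[Si](C(C)C)(C(C)C)C(C)C
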